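The runs were generated by integration with made-up constants, noise included.

| setting | elm | alder | larch | oak | north-west | north |
|---|---|---|---|---|---|---|
| solid substrate | 1 M | 1 M | 1 M | 0.63 M | 1.0 M | 0.30 M |
| reagent | 0.21 M | 0.49 M | 0.98 M | 1.05 M | 1.05 M | 0.250 M |
| remark | run made earlier | run made earlier | run made earlier | run made earlier |  |  |
| time |  |  |  |  | 1.5 h | 1.0 h |

| run | time / min | target / % | solid substrate / % |
|---|---|---|---|
| elm | 8.00 | 0.2 | 90.1 |
| elm | 25.0 | 2.2 | 75.0 |
| elm | 40.0 | 2.6 | 65.2 |
| elm | 60.0 | 3.9 | 55.3 |
| elm | 90.0 | 4.8 | 46.6 |
| alder | 20.0 | 1.8 | 79.2 |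
| alder | 40.0 | 4.3 | 65.5 |
| alder | 50.0 | 5.4 | 58.8 |
| alder | 80.0 | 9.2 | 46.8 |
| alder | 90.0 | 10.7 | 42.7 |
| larch | 20.0 | 1.8 | 79.3 |
| larch | 40.0 | 6.3 | 64.0 |
| larch | 50.0 | 10.3 | 57.3 |
| larch | 80.0 | 15.8 | 42.6 |
| larch | 90.0 | 16.5 | 37.1 |
| oak | 8.00 | 0 | 84.2 |
| oak | 25.0 | 5.8 | 59.8 |
| oak | 40.0 | 12.7 | 41.7 |
| oak | 60.0 | 19.5 | 23.8 |
| oak | 90.0 | 27.3 | 0.4 |

(each reading ± 0.5 percentage points)

- solid substrate is a solid; its amount is given per volume of the solution
- at the start none of the solid substrate is in solution
- what has only dissolved of solid substrate counts as not reacted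

- the flask that ends with the higher amount of target, in percent of the solid substrate charged, or "neither" when 2 percentage points or less lies between them (north-west / north / neither)
- final target, as a percentage of the solid substrate charged, in north-west
- final target, as a percentage of the solid substrate charged, in north

Slowness opened the meeting. The bench chemist noted that in the elm run after 60.0 min target stood at 3.9%, less than the 55.3% of solid substrate, so she treated north, stopped at 1.0 h, as a question of pace. She proposed Y, which elm's readings put at 0.186: moles of target formed in that time per mole of reagent charged.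

The kineticist objected that at 90.0 min the same ratio in larch is 0.168, less than elm's 0.229, so Y belongs near elm's reagent charge, as north's 0.250 M is. He added that elm had lost 0.447 M of solid substrate by 60.0 min, more than north's whole charge of 0.30 M. Y therefore gives north a high figure of 15.5%, and scaling the target by north's charge over elm's loss gives a low figure of 10.4%. As secretary I minuted the middle, 12.9%.

The chair read north-west straight from the runs: at north-west's 1.5 h, the oak reading gives 0.172 M of target and the larch reading 0.165 M, and their mean is 16.8% of north-west's charge. That is more than north's high figure, and 3.9 percentage points above the minuted middle.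

The forecast, lower than my figure for north, named north-west, with 17.5% there and 8.5% in north, taking north-west as “essentially larch or oak with slightly more reagent”.

The flask gives north-west, with 17.2% against 12.0% in north.

    2 reagent → homo dimer (k = 0.00520 M⁻¹ min⁻¹)
    dissolved substrate + reagent → target (k = 0.0150 M⁻¹ min⁻¹)
    reagent → decomposition product (k = 4.50 × 10⁻⁶ min⁻¹)
    dissolved substrate + target → side product (k = 0.0150 M⁻¹ min⁻¹)
    solid substrate ⇌ dissolved substrate, rate k5*(cs5 - [dissolved substrate]) while solid is left; crystals form when [dissolved substrate] > cs5 (solubility = 0.580 M, k = 0.0220 min⁻¹)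

In north, half of the dissolving up to the end is done by 0.226 h, earlier than half of the turnover of the step to target at 0.579 h. The half-life of reagent by that step at the end, 3.0 h, is longer than the 1.0 h run, and 72.3% of north's reagent stands at the end, with Y in north at 0.144. A neighbour flask, like north but with 1.2 M of solid substrate, gets 3.88% of target from Y; computed, that neighbour holds 3.36%, with 63.1% of solid substrate left.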